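**Plan**

- Retrosynthesis first removes the acetate and the C12–C16 arm (cuts at C11–C12 and C13–C16, back to an allylic C11 bromide and methyl acetoacetate) and traces the C8=C9 olefin to a saturated C9 ester on a trans-decalin.
- The decalin is then cut at C5–C10 and C8–C9. Ring B carries the acyl carbon C11 on C9 and the methyl C17 on C8, next to quaternary C10; this is the imprint of an (E)-3-methyl-2-enoyl dienophile (C9=C10) and a methyl-terminated diene (C5=C6–C7=C8), joined through C1–C4 of ring A.
- Forward, the open chain is built linearly: alkyne carboalumination to an allylic alcohol, epoxidation and rearrangement to the C4 aldehyde, olefination to the diene, a second carboalumination with carboxylation, then the auxiliary.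
- Rings A and B close together in one intramolecular Diels–Alder step; afterwards C6=C7 is saturated, C8=C9 introduced, and the side chain and acetate are added.
- C4 comes from a Sharpless epoxidation (D-(−)-tartrate) relayed by a stereospecific siloxymethyl shift; C5 and C10 come from the (S)-benzyl oxazolidinone in the chelated endo transition state; C8 and C9 are transient; alkene geometries come from syn-carboalumination, phosphonate olefination and enol phosphate–cuprate exchange (13E).

Key step: step 10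

Remark: labdane numbering is used throughout (C18 = 4α-CH3, C19 = 4β-CH2O, C20 = 10β-CH3, α = face of H-5; "12,13,14,15,16-pentanorlabdane" is the C15 core C1–C11, C17–C20), and commercial crotyl bromide is taken as its E isomer.

**Route**

Step 1
Reactants: 1 5-chloropent-1-yne
Product: 4 (2E)-6-chloro-3-methylhex-2-en-1-ol, via alkenylalane 2 (not isolated), via lithium aluminate 3 (not isolated)
Conditions: Me3Al (2 equiv), Cp2ZrCl2 (0.25 equiv), CH2Cl2, rt; then n-BuLi, THF/hexane, −78 → 0 °C; (CH2O)n, rt; aq. HCl work-up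
Reagents that add atoms: trimethylaluminium, C[Al](C)C; formaldehyde (as paraformaldehyde), C=O
Why: Negishi zirconium-catalysed carboalumination adds CH3 and Al syn across the terminal alkyne with methyl on the internal carbon, and the derived aluminate is hydroxymethylated with retention, which fixes the (2E) geometry; a primary alkyl chloride is inert to these reagents.

Step 2
Reactants: 4 (2E)-6-chloro-3-methylhex-2-en-1-ol
Product: 5 [(2R,3R)-3-(3-chloropropyl)-3-methyloxiran-2-yl]methanol
Conditions: Ti(OiPr)4 (0.1 equiv), D-(−)-diethyl tartrate (0.12 equiv), t-BuOOH (2 equiv), 4 Å molecular sieves, CH2Cl2, −20 °C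
Reagents that add atoms: tert-butyl hydroperoxide, CC(C)(C)OO
Why: Sharpless asymmetric epoxidation of a geraniol-type (E)-trisubstituted allylic alcohol, in which the D-(−)-tartrate titanium peroxide delivers oxygen to the face giving the (2R,3R)-epoxide (mirror image of the L-(+)-tartrate/geraniol case) and so sets both epoxide centres; any minor enantiomer becomes a separable diastereomer once the auxiliary is attached.

Step 3
Reactants: 5 [(2R,3R)-3-(3-chloropropyl)-3-methyloxiran-2-yl]methanol
Product: 6 tert-butyl{[(2R,3R)-3-(3-chloropropyl)-3-methyloxiran-2-yl]methoxy}dimethylsilane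
Conditions: TBSCl, imidazole, DMF, 0 °C → rt
Reagents that add atoms: tert-butyl(chloro)dimethylsilane, CC(C)(C)[Si](C)(C)Cl
Why: Imidazole-mediated silylation of the primary alcohol touches no stereocentre and installs the group that migrates as CH2OSi in step 4 and protects C19 until step 20.

Step 4
Reactants: 6 tert-butyl{[(2R,3R)-3-(3-chloropropyl)-3-methyloxiran-2-yl]methoxy}dimethylsilane
Product: 7 (2R)-2-({[tert-butyl(dimethyl)silyl]oxy}methyl)-5-chloro-2-methylpentanal
Conditions: MABR [MeAl(OAr)2, Ar = 4-bromo-2,6-di-tert-butylphenyl, 2 equiv, preformed in the flask from Me3Al and ArOH], CH2Cl2, −78 → −40 °C; aq. HCl work-up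
Reagents that add atoms: none
Why: Aluminium-promoted rearrangement of a 2,3-epoxy silyl ether (semipinacol-type 1,2-shift): the bulky Lewis acid opens the epoxide at the tertiary carbon and the siloxymethyl group migrates to it anti to the departing oxygen, so the epoxide configuration is relayed with inversion to the new quaternary centre (future C4) while the other epoxide carbon becomes the formyl group.

Step 5
Reactants: 8 (2E)-1-bromobut-2-ene; 9 triethyl phosphite
Product: 10 diethyl [(2E)-but-2-en-1-yl]phosphonate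
Conditions: neat, 130 °C, EtBr distilled off
Reagents that add atoms: none
Why: Michaelis–Arbuzov reaction (SN2 attack of phosphorus on the primary allylic bromide, then dealkylation of the phosphonium salt by bromide) with retention of the alkene geometry.

Step 6
Reactants: 7 (2R)-2-({[tert-butyl(dimethyl)silyl]oxy}methyl)-5-chloro-2-methylpentanal; 10 diethyl [(2E)-but-2-en-1-yl]phosphonate
Product: 12 tert-butyl{[(2S,3E,5E)-2-(3-chloropropyl)-2-methylhepta-3,5-dien-1-yl]oxy}dimethylsilane, via lithiated phosphonate 11 (not isolated)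
Conditions: n-BuLi, THF, −78 °C; then 7; DMPU, −78 °C → rt
Reagents that add atoms: none
Why: Horner–Wadsworth–Emmons olefination with an allylic phosphonate, whose α-carbanion adds to the non-enolisable aldehyde and loses phosphate to give the new (3E) bond (C5=C6) while the (5E) bond (C7=C8) comes from the reagent; the quaternary centre is untouched and its descriptor changes from R to S only because the formyl carbon becomes a vinyl carbon.

Step 7
Reactants: 12 tert-butyl{[(2S,3E,5E)-2-(3-chloropropyl)-2-methylhepta-3,5-dien-1-yl]oxy}dimethylsilane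
Product: 13 tert-butyl(dimethyl){[(2S,3E,5E)-2-methyl-2-(pent-4-yn-1-yl)hepta-3,5-dien-1-yl]oxy}silane
Conditions: LiC≡CH·H2NCH2CH2NH2, NaI (cat.), DMSO, rt
Reagents that add atoms: lithium acetylide–ethylenediamine complex, [Li+].[C-]#C.NCCN
Why: SN2 alkylation of lithium acetylide by the primary chloride under iodide catalysis; the diene, silyl ether and quaternary centre are inert to the acetylide.

Step 8
Reactants: 13 tert-butyl(dimethyl){[(2S,3E,5E)-2-methyl-2-(pent-4-yn-1-yl)hepta-3,5-dien-1-yl]oxy}silane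
Product: 16 (2E,7S,8E,10E)-7-({[tert-butyl(dimethyl)silyl]oxy}methyl)-3,7-dimethyldodeca-2,8,10-trienoic acid, via alkenylalane 14 (not isolated), via lithium aluminate 15 (not isolated)
Conditions: Me3Al (2.5 equiv), Cp2ZrCl2 (0.25 equiv), CH2Cl2, 0 °C → rt; then n-BuLi, THF, −78 °C; CO2, −78 °C → rt; aq. HCl work-up
Reagents that add atoms: trimethylaluminium, C[Al](C)C; carbon dioxide, O=C=O
Why: A second Negishi carboalumination (syn CH3–Al addition, methyl to the internal carbon) followed by carboxylation of the alkenylaluminate with retention gives the (2E)-3-methyl-2-enoic acid directly; internal conjugated dienes do not carboaluminate under these conditions.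

Step 9
Reactants: 16 (2E,7S,8E,10E)-7-({[tert-butyl(dimethyl)silyl]oxy}methyl)-3,7-dimethyldodeca-2,8,10-trienoic acid; 17 (4S)-4-benzyl-1,3-oxazolidin-2-one
Product: 19 (4S)-4-benzyl-3-[(2E,7S,8E,10E)-7-({[tert-butyl(dimethyl)silyl]oxy}methyl)-3,7-dimethyldodeca-2,8,10-trienoyl]-1,3-oxazolidin-2-one, via mixed pivalic anhydride 18 (not isolated)
Conditions: t-BuCOCl, Et3N, THF, −20 °C; then LiCl, 17, −20 °C → rt
Reagents that add atoms: none
Why: N-Acylation of the oxazolidinone through the mixed pivalic anhydride with LiCl/Et3N activation, attack occurring at the less hindered enoyl carbonyl; no stereocentre is formed and the (2E) geometry is kept.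

Step 10
Reactants: 19 (4S)-4-benzyl-3-[(2E,7S,8E,10E)-7-({[tert-butyl(dimethyl)silyl]oxy}methyl)-3,7-dimethyldodeca-2,8,10-trienoyl]-1,3-oxazolidin-2-one
Product: 20 (4S)-4-benzyl-3-[(4S,5R,8S,9S,10S)-19-{[tert-butyl(dimethyl)silyl]oxy}-12,13,14,15,16-pentanorlabd-6-en-11-oyl]-1,3-oxazolidin-2-one (trans-decalin; 5α-H; 8β-CH3, 9β-acyl and 10β-CH3 cis)
Conditions: Me2AlCl (1.5–2 equiv), CH2Cl2, −30 → 0 °C; aq. HCl work-up
Reagents that add atoms: none
Why: More than one equivalent of Me2AlCl turns the imide into a cationic aluminium chelate that binds both carbonyl oxygens, holds the enoyl unit s-cis and activates C9=C10, which adds to the C5=C6–C7=C8 diene in a concerted, asynchronous [4+2] cycloaddition; the closest known reaction type is the Lewis-acid-promoted intramolecular Diels–Alder reaction of N-enoyl oxazolidinone trienes. Ring B is closed as the new cyclohexene by suprafacial formation of C5–C10 and C8–C9, and ring A is closed by the same C5–C10 bond as the C1–C3 chain and C4 fold into a chair (a six-membered ring through the four-atom link between dienophile and diene). C10 is set by the auxiliary, whose benzyl group covers one face of the chelated dienophile so that the diene adds to the C9-si face; C9 follows from the E dienophile geometry (acyl cis to the C20 methyl), C5 from the endo transition state with the acyl group under the diene, which gives the trans fusion, and C8 from the E geometry of the propenyl terminus. The step needs endo and facial selectivity: the chelated acyl group and the chair-like tether secure the first and the (S)-benzyl group the second, the C4 centre (methyl against CH2OTBS) being almost unbiased. The low intrinsic reactivity of the β,β-disubstituted dienophile is offset by cationic activation, by intramolecularity and by the gem-disubstitution at C4, which favours the folded chain.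

Step 11
Reactants: 20 (4S)-4-benzyl-3-[(4S,5R,8S,9S,10S)-19-{[tert-butyl(dimethyl)silyl]oxy}-12,13,14,15,16-pentanorlabd-6-en-11-oyl]-1,3-oxazolidin-2-one
Product: 21 (4S)-4-benzyl-3-[(4S,5R,8S,9S,10S)-19-{[tert-butyl(dimethyl)silyl]oxy}-12,13,14,15,16-pentanorlabdan-11-oyl]-1,3-oxazolidin-2-one
Conditions: H2 (1 atm), PtO2, EtOAc, rt
Reagents that add atoms: none
Why: Heterogeneous catalytic hydrogenation of the cis-disubstituted C6=C7 bond, with platinum chosen because it migrates double bonds less than palladium, so the 8β-methyl/8α-H arrangement needed in step 14 is kept; no stereocentre is created.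

Step 12
Reactants: 21 (4S)-4-benzyl-3-[(4S,5R,8S,9S,10S)-19-{[tert-butyl(dimethyl)silyl]oxy}-12,13,14,15,16-pentanorlabdan-11-oyl]-1,3-oxazolidin-2-one
Product: 23 (4S,5R,8S,9S,10S)-19-{[tert-butyl(dimethyl)silyl]oxy}-12,13,14,15,16-pentanorlabdan-11-oic acid, via peroxy acid 22 (not isolated)
Conditions: LiOH, H2O2, THF/H2O, 0 °C → rt; then aq. Na2SO3; HCl to pH 3
Reagents that add atoms: hydrogen peroxide (as LiOOH), OO
Why: Hydroperoxide cleavage of the N-acyl oxazolidinone, in which the α-effect nucleophile attacks the exocyclic carbonyl even of a hindered acyl group and sulfite reduces the peracid, the auxiliary being recovered; epimerisation at C9 would be harmless because C9 is planarised in step 14.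

Step 13
Reactants: 23 (4S,5R,8S,9S,10S)-19-{[tert-butyl(dimethyl)silyl]oxy}-12,13,14,15,16-pentanorlabdan-11-oic acid
Product: 24 methyl (4S,5R,8S,9S,10S)-19-{[tert-butyl(dimethyl)silyl]oxy}-12,13,14,15,16-pentanorlabdan-11-oate
Conditions: MeI, K2CO3, DMF, rt
Reagents that add atoms: iodomethane, CI
Why: O-Alkylation of the carboxylate (SN2 at methyl), which is insensitive to the hindrance around C9.

Step 14
Reactants: 24 methyl (4S,5R,8S,9S,10S)-19-{[tert-butyl(dimethyl)silyl]oxy}-12,13,14,15,16-pentanorlabdan-11-oate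
Product: 28 methyl (4S,5R,10S)-19-{[tert-butyl(dimethyl)silyl]oxy}-12,13,14,15,16-pentanorlabd-8-en-11-oate, via lithium enolate 25 (not isolated), via selenide 26 (not isolated), via selenoxide 27 (not isolated)
Conditions: LDA, THF/DMPU, −78 → 0 °C; PhSeBr, −78 °C; then H2O2, pyridine, CH2Cl2, 0 °C → rt
Reagents that add atoms: none
Why: Selenoxide elimination route to an α,β-unsaturated ester: the C9 enolate should be selenenylated from the α face (the β face is flanked by the axial C17 and C20 methyls), and after oxidation the syn-elimination can only use H-8 (cis to selenium, C10 being quaternary), which gives the tetrasubstituted C8=C9 bond and erases the C8 and C9 centres.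

Step 15
Reactants: 28 methyl (4S,5R,10S)-19-{[tert-butyl(dimethyl)silyl]oxy}-12,13,14,15,16-pentanorlabd-8-en-11-oate
Product: 29 (4S,5R,10S)-19-{[tert-butyl(dimethyl)silyl]oxy}-12,13,14,15,16-pentanorlabd-8-en-11-ol
Conditions: i-Bu2AlH, CH2Cl2, −78 → 0 °C; aq. Rochelle salt work-up
Reagents that add atoms: none
Why: 1,2-Reduction of the conjugated ester by two hydride transfers from the aluminium hydride gives the allylic alcohol and leaves the silyl ether and the tetrasubstituted alkene untouched.

Step 16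
Reactants: 29 (4S,5R,10S)-19-{[tert-butyl(dimethyl)silyl]oxy}-12,13,14,15,16-pentanorlabd-8-en-11-ol
Product: 30 (4S,5R,10S)-11-bromo-19-{[tert-butyl(dimethyl)silyl]oxy}-12,13,14,15,16-pentanorlabd-8-ene
Conditions: CBr4, PPh3, CH2Cl2, 0 °C
Reagents that add atoms: tetrabromomethane, BrC(Br)(Br)Br
Why: Appel bromination (bromide displaces the alkoxyphosphonium group at primary C11) under neutral conditions that spare the silyl ether and avoid acid-induced migration of the alkene.

Step 17
Reactants: 30 (4S,5R,10S)-11-bromo-19-{[tert-butyl(dimethyl)silyl]oxy}-12,13,14,15,16-pentanorlabd-8-ene; 31 methyl 3-oxobutanoate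
Product: 33 methyl (4S,5R,10S)-19-{[tert-butyl(dimethyl)silyl]oxy}-13-oxo-16-norlabd-8-en-15-oate, via acetoacetate dianion 32 (not isolated)
Conditions: 31, NaH then n-BuLi, THF, 0 °C; then 30, 0 °C → rt; aq. HCl work-up
Reagents that add atoms: none
Why: γ-Alkylation of the acetoacetate dianion, whose more nucleophilic terminal carbon displaces the primary allylic bromide by SN2, forms C11–C12 and delivers C12–C15.

Step 18
Reactants: 33 methyl (4S,5R,10S)-19-{[tert-butyl(dimethyl)silyl]oxy}-13-oxo-16-norlabd-8-en-15-oate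
Product: 35 methyl (4S,5R,10S,13Z)-13-[(diethoxyphosphoryl)oxy]-19-{[tert-butyl(dimethyl)silyl]oxy}-16-norlabda-8,13-dien-15-oate, via sodium enolate 34 (not isolated)
Conditions: NaH, Et2O, 0 °C; ClP(O)(OEt)2, 0 °C → rt
Reagents that add atoms: diethyl chlorophosphate, CCOP(=O)(Cl)OCC
Why: O-Phosphorylation of the chelated sodium enolate of the β-keto ester gives the (Z)-enol phosphate, in which the phosphate is cis to the ester.

Step 19
Reactants: 35 methyl (4S,5R,10S,13Z)-13-[(diethoxyphosphoryl)oxy]-19-{[tert-butyl(dimethyl)silyl]oxy}-16-norlabda-8,13-dien-15-oate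
Product: 36 methyl (4S,5R,10S,13E)-19-{[tert-butyl(dimethyl)silyl]oxy}labda-8,13-dien-15-oate
Conditions: Me2CuLi (from MeLi and CuI), Et2O, −78 → −45 °C; aq. NH4Cl
Reagents that add atoms: lithium dimethylcuprate, [Li+].C[Cu-]C
Why: Cuprate addition–elimination on the β-phosphoryloxy enoate replaces phosphate by methyl (C16) with retention, so the (Z)-enol phosphate gives the (13E)-enoate; the tetrasubstituted alkene and silyl ether are inert.

Step 20
Reactants: 36 methyl (4S,5R,10S,13E)-19-{[tert-butyl(dimethyl)silyl]oxy}labda-8,13-dien-15-oate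
Product: 38 methyl (4S,5R,10S,13E)-19-acetoxylabda-8,13-dien-15-oate, via alcohol 37 (not isolated)
Conditions: n-Bu4NF, THF, rt; then Ac2O, Et3N, DMAP (cat.), rt
Reagents that add atoms: acetic anhydride, CC(=O)OC(C)=O
Why: Fluoride cleavage of the neopentyl silyl ether followed by DMAP-catalysed acetylation of the liberated C19 alcohol in the same flask; the enoate and both alkenes are unaffected and no stereocentre changes.

**Compound list**

1 | 5-chloropent-1-yne | C#CCCCCl | starting material
2 | [(1E)-5-chloro-2-methylpent-1-en-1-yl]dimethylalane | C[Al](C)/C=C(\C)CCCCl | intermediate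
3 | lithium butyl[(1E)-5-chloro-2-methylpent-1-en-1-yl]dimethylaluminate | [Li+].CCCC[Al-](C)(C)/C=C(\C)CCCCl | intermediate
4 | (2E)-6-chloro-3-methylhex-2-en-1-ol | OC/C=C(\C)CCCCl | intermediate
5 | [(2R,3R)-3-(3-chloropropyl)-3-methyloxiran-2-yl]methanol | OC[C@H]1O[C@]1(C)CCCCl | intermediate
6 | tert-butyl{[(2R,3R)-3-(3-chloropropyl)-3-methyloxiran-2-yl]methoxy}dimethylsilane | CC(C)(C)[Si](C)(C)OC[C@H]1O[C@]1(C)CCCCl | intermediate
7 | (2R)-2-({[tert-butyl(dimethyl)silyl]oxy}methyl)-5-chloro-2-methylpentanal | ClCCC[C@](C)(CO[Si](C)(C)C(C)(C)C)C=O | intermediate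
8 | (2E)-1-bromobut-2-ene [(E)-crotyl bromide] | C/C=C/CBr | starting material
9 | triethyl phosphite | CCOP(OCC)OCC | starting material
10 | diethyl [(2E)-but-2-en-1-yl]phosphonate | CCOP(=O)(OCC)C/C=C/C | intermediate
11 | lithium (2E)-1-(diethoxyphosphoryl)but-2-en-1-ide (α-lithio derivative of 10) | [Li+].CCOP(=O)(OCC)[CH-]/C=C/C | intermediate
12 | tert-butyl{[(2S,3E,5E)-2-(3-chloropropyl)-2-methylhepta-3,5-dien-1-yl]oxy}dimethylsilane | ClCCC[C@](C)(CO[Si](C)(C)C(C)(C)C)/C=C/C=C/C | intermediate
13 | tert-butyl(dimethyl){[(2S,3E,5E)-2-methyl-2-(pent-4-yn-1-yl)hepta-3,5-dien-1-yl]oxy}silane | C#CCCC[C@](C)(CO[Si](C)(C)C(C)(C)C)/C=C/C=C/C | intermediate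
14 | [(1E,6S,7E,9E)-6-({[tert-butyl(dimethyl)silyl]oxy}methyl)-2,6-dimethylundeca-1,7,9-trien-1-yl]dimethylalane | C[Al](C)/C=C(\C)CCC[C@](C)(CO[Si](C)(C)C(C)(C)C)/C=C/C=C/C | intermediate
15 | lithium butyl aluminate of 14 | [Li+].CCCC[Al-](C)(C)/C=C(\C)CCC[C@](C)(CO[Si](C)(C)C(C)(C)C)/C=C/C=C/C | intermediate
16 | (2E,7S,8E,10E)-7-({[tert-butyl(dimethyl)silyl]oxy}methyl)-3,7-dimethyldodeca-2,8,10-trienoic acid | OC(=O)/C=C(\C)CCC[C@](C)(CO[Si](C)(C)C(C)(C)C)/C=C/C=C/C | intermediate
17 | (4S)-4-benzyl-1,3-oxazolidin-2-one | O=C1N[C@@H](Cc2ccccc2)CO1 | starting material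
18 | mixed anhydride of 16 with 2,2-dimethylpropanoic acid | CC(C)(C)C(=O)OC(=O)/C=C(\C)CCC[C@](C)(CO[Si](C)(C)C(C)(C)C)/C=C/C=C/C | intermediate
19 | (4S)-4-benzyl-3-[(2E,7S,8E,10E)-7-({[tert-butyl(dimethyl)silyl]oxy}methyl)-3,7-dimethyldodeca-2,8,10-trienoyl]-1,3-oxazolidin-2-one | O=C1OC[C@H](Cc2ccccc2)N1C(=O)/C=C(\C)CCC[C@](C)(CO[Si](C)(C)C(C)(C)C)/C=C/C=C/C | intermediate
20 | (4S)-4-benzyl-3-[(4S,5R,8S,9S,10S)-19-{[tert-butyl(dimethyl)silyl]oxy}-12,13,14,15,16-pentanorlabd-6-en-11-oyl]-1,3-oxazolidin-2-one | O=C1OC[C@H](Cc2ccccc2)N1C(=O)[C@H]3[C@@H](C)C=C[C@H]4[C@@](C)(CO[Si](C)(C)C(C)(C)C)CCC[C@]34C | intermediate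
21 | (4S)-4-benzyl-3-[(4S,5R,8S,9S,10S)-19-{[tert-butyl(dimethyl)silyl]oxy}-12,13,14,15,16-pentanorlabdan-11-oyl]-1,3-oxazolidin-2-one | O=C1OC[C@H](Cc2ccccc2)N1C(=O)[C@H]3[C@@H](C)CC[C@H]4[C@@](C)(CO[Si](C)(C)C(C)(C)C)CCC[C@]34C | intermediate
22 | (4S,5R,8S,9S,10S)-19-{[tert-butyl(dimethyl)silyl]oxy}-12,13,14,15,16-pentanorlabdane-11-peroxoic acid | OOC(=O)[C@H]1[C@@H](C)CC[C@H]2[C@@](C)(CO[Si](C)(C)C(C)(C)C)CCC[C@]12C | intermediate
23 | (4S,5R,8S,9S,10S)-19-{[tert-butyl(dimethyl)silyl]oxy}-12,13,14,15,16-pentanorlabdan-11-oic acid | OC(=O)[C@H]1[C@@H](C)CC[C@H]2[C@@](C)(CO[Si](C)(C)C(C)(C)C)CCC[C@]12C | intermediate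
24 | methyl (4S,5R,8S,9S,10S)-19-{[tert-butyl(dimethyl)silyl]oxy}-12,13,14,15,16-pentanorlabdan-11-oate | COC(=O)[C@H]1[C@@H](C)CC[C@H]2[C@@](C)(CO[Si](C)(C)C(C)(C)C)CCC[C@]12C | intermediate
25 | lithium enolate of 24 (C9=C11) | [Li+].COC([O-])=C1[C@@H](C)CC[C@H]2[C@@](C)(CO[Si](C)(C)C(C)(C)C)CCC[C@]12C | intermediate
26 | methyl (4S,5S,8S,9R,10S)-19-{[tert-butyl(dimethyl)silyl]oxy}-9-(phenylselanyl)-12,13,14,15,16-pentanorlabdan-11-oate (9α-SePh) | COC(=O)[C@@]1([Se]c3ccccc3)[C@@H](C)CC[C@H]2[C@@](C)(CO[Si](C)(C)C(C)(C)C)CCC[C@]12C | intermediate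
27 | Se-oxide of 26 | COC(=O)[C@@]1([Se](=O)c3ccccc3)[C@@H](C)CC[C@H]2[C@@](C)(CO[Si](C)(C)C(C)(C)C)CCC[C@]12C | intermediate
28 | methyl (4S,5R,10S)-19-{[tert-butyl(dimethyl)silyl]oxy}-12,13,14,15,16-pentanorlabd-8-en-11-oate | COC(=O)C1=C(C)CC[C@H]2[C@@](C)(CO[Si](C)(C)C(C)(C)C)CCC[C@]12C | intermediate
29 | (4S,5R,10S)-19-{[tert-butyl(dimethyl)silyl]oxy}-12,13,14,15,16-pentanorlabd-8-en-11-ol | OCC1=C(C)CC[C@H]2[C@@](C)(CO[Si](C)(C)C(C)(C)C)CCC[C@]12C | intermediate
30 | (4S,5R,10S)-11-bromo-19-{[tert-butyl(dimethyl)silyl]oxy}-12,13,14,15,16-pentanorlabd-8-ene | BrCC1=C(C)CC[C@H]2[C@@](C)(CO[Si](C)(C)C(C)(C)C)CCC[C@]12C | intermediate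
31 | methyl 3-oxobutanoate (methyl acetoacetate) | COC(=O)CC(C)=O | starting material
32 | sodium lithium dianion of 31 | [Na+].[Li+].COC([O-])=CC([O-])=C | intermediate
33 | methyl (4S,5R,10S)-19-{[tert-butyl(dimethyl)silyl]oxy}-13-oxo-16-norlabd-8-en-15-oate | COC(=O)CC(=O)CCC1=C(C)CC[C@H]2[C@@](C)(CO[Si](C)(C)C(C)(C)C)CCC[C@]12C | intermediate
34 | sodium (13Z)-enolate of 33 | [Na+].COC(=O)/C=C(\[O-])CCC1=C(C)CC[C@H]2[C@@](C)(CO[Si](C)(C)C(C)(C)C)CCC[C@]12C | intermediate
35 | methyl (4S,5R,10S,13Z)-13-[(diethoxyphosphoryl)oxy]-19-{[tert-butyl(dimethyl)silyl]oxy}-16-norlabda-8,13-dien-15-oate | COC(=O)/C=C(\OP(=O)(OCC)OCC)CCC1=C(C)CC[C@H]2[C@@](C)(CO[Si](C)(C)C(C)(C)C)CCC[C@]12C | intermediate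
36 | methyl (4S,5R,10S,13E)-19-{[tert-butyl(dimethyl)silyl]oxy}labda-8,13-dien-15-oate | COC(=O)/C=C(\C)CCC1=C(C)CC[C@H]2[C@@](C)(CO[Si](C)(C)C(C)(C)C)CCC[C@]12C | intermediate
37 | methyl (4S,5R,10S,13E)-19-hydroxylabda-8,13-dien-15-oate | COC(=O)/C=C(\C)CCC1=C(C)CC[C@H]2[C@@](C)(CO)CCC[C@]12C | intermediate
38 | methyl (4S,5R,10S,13E)-19-acetoxylabda-8,13-dien-15-oate (CNP0308505.1) | COC(=O)/C=C(\C)CCC1=C(C)CC[C@H]2[C@@](C)(COC(C)=O)CCC[C@]12C | target

**Step count and risks**

Total steps: 20. Longest linear sequence: 19 steps (steps 1–4 and 6–20; step 5 is a one-step branch).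

Steps most likely to fail:

1. Step 10. The β,β-disubstituted dienophile may add too slowly at the temperatures where the chelate is selective, so that on warming diene isomerisation, oligomerisation or loss of facial control compete. The fallback changes the activating group to formyl and moves absolute control to a chiral Lewis acid. It sets out from alkyne 13: carboalumination as in step 8, but with paraformaldehyde as the quench, should give the (2E,8E,10E)-trienol F1. MnO2 oxidation should give the trienal F2. Cyclisation with a triflimide-activated, diphenylprolinol-derived chiral oxazaborolidine (the antipode that sends the diene to the same dienophile face) in CH2Cl2 at −78 → −20 °C should give the bicyclic aldehyde F3. Pinnick oxidation (NaClO2, NaH2PO4, 2-methylbut-2-ene) should give the Δ6 acid F4, and hydrogenation over PtO2 returns to the route at acid 23.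

2. Step 14. Deprotonation of the congested C9–H may be incomplete, or selenenylation may occur from the β face and leave no syn β-hydrogen, so the elimination stalls. The fallback moves to the aldehyde oxidation level, where enolisation is thermodynamic and dehydrogenation is palladium-mediated. It sets out from ester 24: LiAlH4 should give the primary alcohol F5 and Dess–Martin periodinane the aldehyde F6. TMSCl/Et3N/NaI in MeCN should give the exocyclic silyl enol ether F7. Saegusa–Ito oxidation with Pd(OAc)2 in MeCN should give the enal F8, the palladium enolate being free to reach the α face and remove H-8. Luche reduction (NaBH4, CeCl3, MeOH) returns to the route at allylic alcohol 29.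

3. Step 6. The ambident allylic anion may attack the hindered aldehyde through its γ-carbon, and E control at the new double bond may be incomplete; any Z-crotyl impurity in the reagent adds further diene isomers that cyclise poorly. The fallback builds the diene in two stereodefined metal-mediated steps. It sets out from aldehyde 7: Takai olefination (CrCl2, CHI3, THF, 0 °C) should give the (E)-vinyl iodide F9. Suzuki–Miyaura coupling with (E)-prop-1-enylboronic acid (Pd(PPh3)4, aq. K3PO4, THF) returns to the route at diene 12.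

**Further compounds**

F1 | step 10 | (2E,7S,8E,10E)-7-({[tert-butyl(dimethyl)silyl]oxy}methyl)-3,7-dimethyldodeca-2,8,10-trien-1-ol | OC/C=C(\C)CCC[C@](C)(CO[Si](C)(C)C(C)(C)C)/C=C/C=C/C
F2 | step 10 | (2E,7S,8E,10E)-7-({[tert-butyl(dimethyl)silyl]oxy}methyl)-3,7-dimethyldodeca-2,8,10-trienal | O=C/C=C(\C)CCC[C@](C)(CO[Si](C)(C)C(C)(C)C)/C=C/C=C/C
F3 | step 10 | (4S,5R,8S,9S,10S)-19-{[tert-butyl(dimethyl)silyl]oxy}-12,13,14,15,16-pentanorlabd-6-en-11-al | O=C[C@H]1[C@@H](C)C=C[C@H]2[C@@](C)(CO[Si](C)(C)C(C)(C)C)CCC[C@]12C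
F4 | step 10 | (4S,5R,8S,9S,10S)-19-{[tert-butyl(dimethyl)silyl]oxy}-12,13,14,15,16-pentanorlabd-6-en-11-oic acid | OC(=O)[C@H]1[C@@H](C)C=C[C@H]2[C@@](C)(CO[Si](C)(C)C(C)(C)C)CCC[C@]12C
F5 | step 14 | (4S,5R,8S,9S,10S)-19-{[tert-butyl(dimethyl)silyl]oxy}-12,13,14,15,16-pentanorlabdan-11-ol | OC[C@H]1[C@@H](C)CC[C@H]2[C@@](C)(CO[Si](C)(C)C(C)(C)C)CCC[C@]12C
F6 | step 14 | (4S,5R,8S,9S,10S)-19-{[tert-butyl(dimethyl)silyl]oxy}-12,13,14,15,16-pentanorlabdan-11-al | O=C[C@H]1[C@@H](C)CC[C@H]2[C@@](C)(CO[Si](C)(C)C(C)(C)C)CCC[C@]12C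
F7 | step 14 | (4S,5R,8S,10S)-19-{[tert-butyl(dimethyl)silyl]oxy}-11-[(trimethylsilyl)oxy]-12,13,14,15,16-pentanorlabd-9(11)-ene | C[Si](C)(C)OC=C1[C@@H](C)CC[C@H]2[C@@](C)(CO[Si](C)(C)C(C)(C)C)CCC[C@]12C
F8 | step 14 | (4S,5R,10S)-19-{[tert-butyl(dimethyl)silyl]oxy}-12,13,14,15,16-pentanorlabd-8-en-11-al | O=CC1=C(C)CC[C@H]2[C@@](C)(CO[Si](C)(C)C(C)(C)C)CCC[C@]12C
F9 | step 6 | tert-butyl{[(2S,3E)-2-(3-chloropropyl)-4-iodo-2-methylbut-3-en-1-yl]oxy}dimethylsilane | ClCCC[C@](C)(CO[Si](C)(C)C(C)(C)C)/C=C/I
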